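**Retrosynthetic overview**
1. Target 23 ⇐ bis-MOM diketone 22 ⇐ aldol 21 ⇐ intermolecular aldol addition of the kinetic lithium enolate of methyl ketone 19 to enal 3 (joins the core to the styryl arm).
2. 19 ⇐ Weinreb amide 18 ⇐ ring-closing metathesis of diene 17 (C3=C4); the cyclohexene is the only carbocycle made and is formed last.
3. 17 ⇐ trans-δ-lactone 14 (temporary ring, formed first); lactone equilibration fixes C1 relative to C6, and opening gives the amide and the allyl arm.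
4. 14 ⇐ lactone ester 11 + cinnamyl carbonate 7 by Ir-catalysed branched allylation (sets C2), then dealkoxycarbonylation.
5. 11 ⇐ organocatalytic Michael addition of dimethyl malonate 8 to enal 3 (sets C6); 3 comes from vanillin 1, 7 from veratraldehyde 4.

Assumption: the target is made as drawn, (1S,2S,6S), acyl trans to the C2 aryl and cis to the C6 aryl; the two chiral catalysts are taken to induce in their usual sense, and if a first run shows the antipode at that centre the mirror-image catalyst or ligand is used with nothing else changed.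

**Route**

Step 1
Reactants: 1 vanillin (4-hydroxy-3-methoxybenzaldehyde)
Product: 2 3-methoxy-4-(methoxymethoxy)benzaldehyde
Conditions: MOMCl, i-Pr2NEt, CH2Cl2, 0 °C → rt
Reagents that add atoms: chloromethyl methyl ether, COCCl
Why: O-alkylation of the phenoxide (MOM ether formation) masks the phenol with a group stable to bases, hydrides and organometallics and removable with acid at the end.

Step 2
Reactants: 2 3-methoxy-4-(methoxymethoxy)benzaldehyde
Product: 3 (2E)-3-[3-methoxy-4-(methoxymethoxy)phenyl]prop-2-enal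
Conditions: Ph3P=CHCHO (1.3 equiv), toluene, 90 °C
Reagents that add atoms: (triphenylphosphoranylidene)acetaldehyde, O=CC=P(c1ccccc1)(c1ccccc1)c1ccccc1
Why: Wittig olefination with a stabilised ylide gives the E-enal in one two-carbon homologation.

Step 3
Reactants: 4 veratraldehyde (3,4-dimethoxybenzaldehyde)
Product: 5 ethyl (2E)-3-(3,4-dimethoxyphenyl)prop-2-enoate
Conditions: (EtO)2P(O)CH2CO2Et, NaH, THF, 0 °C → rt
Reagents that add atoms: triethyl phosphonoacetate, CCOC(=O)CP(=O)(OCC)OCC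
Why: Horner–Wadsworth–Emmons olefination is reliably E-selective for aryl aldehydes.

Step 4
Reactants: 5 ethyl (2E)-3-(3,4-dimethoxyphenyl)prop-2-enoate
Product: 6 (2E)-3-(3,4-dimethoxyphenyl)prop-2-en-1-ol
Conditions: i-Bu2AlH (2.2 equiv), CH2Cl2, −78 °C; aq. potassium sodium tartrate (KNaC4H4O6)
Reagents that add atoms: none
Why: 1,2-reduction of the enoate by i-Bu2AlH at low temperature gives the allylic alcohol without touching the C=C bond.

Step 5
Reactants: 6 (2E)-3-(3,4-dimethoxyphenyl)prop-2-en-1-ol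
Product: 7 (2E)-3-(3,4-dimethoxyphenyl)prop-2-en-1-yl methyl carbonate
Conditions: ClCO2Me, pyridine, CH2Cl2, 0 °C
Reagents that add atoms: methyl chloroformate, COC(=O)Cl
Why: O-acylation gives the linear allylic carbonate, the standard electrophile for Ir-catalysed allylic substitution.

Step 6
Reactants: 3 (2E)-3-[3-methoxy-4-(methoxymethoxy)phenyl]prop-2-enal; 8 dimethyl malonate
Product: 9 dimethyl 2-{(1S)-1-[3-methoxy-4-(methoxymethoxy)phenyl]-3-oxopropyl}propanedioate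
Conditions: (R)-2-{bis[3,5-bis(trifluoromethyl)phenyl][(trimethylsilyl)oxy]methyl}pyrrolidine (10 mol%), EtOH, 0 °C, 3–4 d
Reagents that add atoms: none
Why: Iminium-catalysed asymmetric Michael addition, in which the C(Ar)2OSiMe3 group of the (R)-catalyst blocks the Si face of C-β of the E-iminium ion so the malonate adds to the Re face and sets the future ring C6 as S.

Step 7
Reactants: 9 dimethyl 2-{(1S)-1-[3-methoxy-4-(methoxymethoxy)phenyl]-3-oxopropyl}propanedioate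
Product: 11 methyl (3S,4S)-4-[3-methoxy-4-(methoxymethoxy)phenyl]-2-oxooxane-3-carboxylate (trans), via hydroxy diester 10 (not isolated)
Conditions: NaBH4, MeOH, 0 °C; then PPTS (5 mol%), toluene, 50 °C
Reagents that add atoms: none
Why: Chemoselective borohydride reduction of the aldehyde followed by lactonisation (intramolecular transesterification) gives the δ-lactone, whose epimerisable C3 settles trans to the aryl group.

Step 8
Reactants: 11 methyl (3S,4S)-4-[3-methoxy-4-(methoxymethoxy)phenyl]-2-oxooxane-3-carboxylate; 7 (2E)-3-(3,4-dimethoxyphenyl)prop-2-en-1-yl methyl carbonate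
Product: 12 methyl (3S,4R)-3-[(1R)-1-(3,4-dimethoxyphenyl)prop-2-en-1-yl]-4-[3-methoxy-4-(methoxymethoxy)phenyl]-2-oxooxane-3-carboxylate (major C3 epimer drawn; the minor one converges in step 9)
Conditions: [Ir(cod)Cl]2 (2 mol%), (Ra,R,R)-O,O'-(1,1'-binaphthalene-2,2'-diyl) N,N-bis(1-phenylethyl)phosphoramidite (4 mol%), 1,5,7-triazabicyclo[4.4.0]dec-5-ene (8 mol%), THF, 25 → 50 °C
Reagents that add atoms: none
Why: Ir-catalysed asymmetric allylic alkylation, in which the soft lactone-ester enolate attacks the aryl-substituted terminus of the allyl–Ir complex (branched product) and the ligand sets the future ring C2 (R here only because CIP priorities change; it is S from 13 on).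

Step 9
Reactants: 12 methyl (3S,4R)-3-[(1R)-1-(3,4-dimethoxyphenyl)prop-2-en-1-yl]-4-[3-methoxy-4-(methoxymethoxy)phenyl]-2-oxooxane-3-carboxylate
Product: 14 (3S,4S)-3-[(1S)-1-(3,4-dimethoxyphenyl)prop-2-en-1-yl]-4-[3-methoxy-4-(methoxymethoxy)phenyl]oxan-2-one, via lactone C3-epimer mixture 13 (not isolated)
Conditions: LiCl, H2O, DMSO, 140 °C; then DBU (0.3 equiv), toluene, 60 °C
Reagents that add atoms: none
Why: Krapcho dealkoxycarbonylation followed by base equilibration through the lactone enolate places the two large ring substituents trans, which is the relationship that becomes acyl cis to the C6 aryl in the cyclohexene and so sets the future ring C1 as S.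

Step 10
Reactants: 14 (3S,4S)-3-[(1S)-1-(3,4-dimethoxyphenyl)prop-2-en-1-yl]-4-[3-methoxy-4-(methoxymethoxy)phenyl]oxan-2-one
Product: 15 (2S,3S)-2-[(1S)-1-(3,4-dimethoxyphenyl)prop-2-en-1-yl]-5-hydroxy-N-methoxy-3-[3-methoxy-4-(methoxymethoxy)phenyl]-N-methylpentanamide
Conditions: MeNHOMe·HCl (3 equiv), AlMe3 (3 equiv), CH2Cl2, 0 °C → rt; aq. potassium sodium tartrate (KNaC4H4O6); used crude
Reagents that add atoms: N,O-dimethylhydroxylamine hydrochloride, CNOC.Cl
Why: Weinreb aminolysis of the lactone by the aluminium amide opens the ring without base-mediated enolisation, so the three stereocentres are untouched.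

Step 11
Reactants: 15 (2S,3S)-2-[(1S)-1-(3,4-dimethoxyphenyl)prop-2-en-1-yl]-5-hydroxy-N-methoxy-3-[3-methoxy-4-(methoxymethoxy)phenyl]-N-methylpentanamide
Product: 16 (2S,3S)-2-[(1S)-1-(3,4-dimethoxyphenyl)prop-2-en-1-yl]-N-methoxy-3-[3-methoxy-4-(methoxymethoxy)phenyl]-N-methyl-5-oxopentanamide
Conditions: Dess–Martin periodinane (1.3 equiv), pyridine, CH2Cl2, 0 °C → rt
Reagents that add atoms: none
Why: Dess–Martin oxidation of the primary alcohol is mild and immediate, which also forestalls re-lactonisation of the δ-hydroxy amide.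

Step 12
Reactants: 16 (2S,3S)-2-[(1S)-1-(3,4-dimethoxyphenyl)prop-2-en-1-yl]-N-methoxy-3-[3-methoxy-4-(methoxymethoxy)phenyl]-N-methyl-5-oxopentanamide
Product: 17 (2S,3S)-2-[(1S)-1-(3,4-dimethoxyphenyl)prop-2-en-1-yl]-N-methoxy-3-[3-methoxy-4-(methoxymethoxy)phenyl]-N-methylhex-5-enamide
Conditions: Ph3PCH3Br (1.6 equiv), KN(SiMe3)2 (1.5 equiv), THF, 0 °C; then 16, −78 → 0 °C
Reagents that add atoms: methyltriphenylphosphonium bromide, [Br-].C[P+](c1ccccc1)(c1ccccc1)c1ccccc1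
Why: Wittig methylenation converts the aldehyde into the allyl arm while the Weinreb amide is inert to the ylide at low temperature.

Step 13
Reactants: 17 (2S,3S)-2-[(1S)-1-(3,4-dimethoxyphenyl)prop-2-en-1-yl]-N-methoxy-3-[3-methoxy-4-(methoxymethoxy)phenyl]-N-methylhex-5-enamide
Product: 18 (1S,2S,6S)-2-(3,4-dimethoxyphenyl)-N-methoxy-6-[3-methoxy-4-(methoxymethoxy)phenyl]-N-methylcyclohex-3-ene-1-carboxamide
Conditions: second-generation Grubbs catalyst RuCl2(=CHPh)(PCy3)(H2IMes) (3 mol%), CH2Cl2 (0.01 M), 40 °C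
Reagents that add atoms: none
Why: Ring-closing metathesis of the 1,7-diene closes the six-membered ring with the double bond fixed at C3=C4 and no stereocentre involved.

Step 14
Reactants: 18 (1S,2S,6S)-2-(3,4-dimethoxyphenyl)-N-methoxy-6-[3-methoxy-4-(methoxymethoxy)phenyl]-N-methylcyclohex-3-ene-1-carboxamide
Product: 19 1-{(1S,2S,6S)-2-(3,4-dimethoxyphenyl)-6-[3-methoxy-4-(methoxymethoxy)phenyl]cyclohex-3-en-1-yl}ethan-1-one
Conditions: MeLi (2.5 equiv), THF, −78 → −20 °C; then AcOH, −78 °C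
Reagents that add atoms: methyllithium, [Li]C
Why: Weinreb ketone synthesis, in which the chelated tetrahedral intermediate survives until the cold quench so there is no over-addition and no enolisable ketone in the basic medium.

Step 15
Reactants: 19 1-{(1S,2S,6S)-2-(3,4-dimethoxyphenyl)-6-[3-methoxy-4-(methoxymethoxy)phenyl]cyclohex-3-en-1-yl}ethan-1-one; 3 (2E)-3-[3-methoxy-4-(methoxymethoxy)phenyl]prop-2-enal
Product: 21 (4E)-1-{(1S,2S,6S)-2-(3,4-dimethoxyphenyl)-6-[3-methoxy-4-(methoxymethoxy)phenyl]cyclohex-3-en-1-yl}-3-hydroxy-5-[3-methoxy-4-(methoxymethoxy)phenyl]pent-4-en-1-one (mixture at the carbinol carbon), via lithium enolate 20 (not isolated)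
Conditions: LiN(SiMe3)2 (1.1 equiv), THF, −78 °C, 45 min; 3 (1.2 equiv), −78 °C; AcOH in THF, −78 °C
Reagents that add atoms: none
Why: Directed intermolecular aldol addition, in which kinetic deprotonation takes the unhindered methyl group rather than the shielded C1–H and the enolate adds 1,2 to the enal (the new carbinol centre is oxidised away next).

Step 16
Reactants: 21 (4E)-1-{(1S,2S,6S)-2-(3,4-dimethoxyphenyl)-6-[3-methoxy-4-(methoxymethoxy)phenyl]cyclohex-3-en-1-yl}-3-hydroxy-5-[3-methoxy-4-(methoxymethoxy)phenyl]pent-4-en-1-one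
Product: 22 (2Z,4E)-1-{(1S,2S,6S)-2-(3,4-dimethoxyphenyl)-6-[3-methoxy-4-(methoxymethoxy)phenyl]cyclohex-3-en-1-yl}-3-hydroxy-5-[3-methoxy-4-(methoxymethoxy)phenyl]penta-2,4-dien-1-one (enol form of the 1,3-diketone)
Conditions: Dess–Martin periodinane (1.5 equiv), CH2Cl2, 0 °C → rt
Reagents that add atoms: none
Why: Dess–Martin oxidation of a β-hydroxy ketone gives the 1,3-diketone, which rests as the chelated enol and thereby shields C1–H from enolisation.

Step 17
Reactants: 22 (2Z,4E)-1-{(1S,2S,6S)-2-(3,4-dimethoxyphenyl)-6-[3-methoxy-4-(methoxymethoxy)phenyl]cyclohex-3-en-1-yl}-3-hydroxy-5-[3-methoxy-4-(methoxymethoxy)phenyl]penta-2,4-dien-1-one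
Product: 23 (2Z,4E)-1-[(1S,2S,6S)-2-(3,4-dimethoxyphenyl)-6-(4-hydroxy-3-methoxyphenyl)cyclohex-3-en-1-yl]-3-hydroxy-5-(4-hydroxy-3-methoxyphenyl)penta-2,4-dien-1-one (CNP0290899.2)
Conditions: 3 M aq. HCl, MeOH/THF, 40 °C
Reagents that add atoms: none
Why: Acid-catalysed acetal hydrolysis removes both aryl MOM ethers under conditions that curcumin-type enolised diketones, aryl methyl ethers and the ring alkene tolerate.

**Compound list**
1 | vanillin (4-hydroxy-3-methoxybenzaldehyde) | COc1cc(C=O)ccc1O | starting material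
2 | 3-methoxy-4-(methoxymethoxy)benzaldehyde | COCOc1ccc(C=O)cc1OC | intermediate
3 | (2E)-3-[3-methoxy-4-(methoxymethoxy)phenyl]prop-2-enal | COCOc1ccc(/C=C/C=O)cc1OC | intermediate
4 | veratraldehyde (3,4-dimethoxybenzaldehyde) | COc1ccc(C=O)cc1OC | starting material
5 | ethyl (2E)-3-(3,4-dimethoxyphenyl)prop-2-enoate | CCOC(=O)/C=C/c1ccc(OC)c(OC)c1 | intermediate
6 | (2E)-3-(3,4-dimethoxyphenyl)prop-2-en-1-ol | OC/C=C/c1ccc(OC)c(OC)c1 | intermediate
7 | (2E)-3-(3,4-dimethoxyphenyl)prop-2-en-1-yl methyl carbonate | COC(=O)OC/C=C/c1ccc(OC)c(OC)c1 | intermediate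
8 | dimethyl malonate (dimethyl propanedioate) | COC(=O)CC(=O)OC | starting material
9 | dimethyl 2-{(1S)-1-[3-methoxy-4-(methoxymethoxy)phenyl]-3-oxopropyl}propanedioate | O=CC[C@H](c1ccc(OCOC)c(OC)c1)C(C(=O)OC)C(=O)OC | intermediate
10 | dimethyl 2-{(1S)-3-hydroxy-1-[3-methoxy-4-(methoxymethoxy)phenyl]propyl}propanedioate | OCC[C@H](c1ccc(OCOC)c(OC)c1)C(C(=O)OC)C(=O)OC | intermediate
11 | methyl (3S,4S)-4-[3-methoxy-4-(methoxymethoxy)phenyl]-2-oxooxane-3-carboxylate (trans) | O=C1OCC[C@H](c2ccc(OCOC)c(OC)c2)[C@H]1C(=O)OC | intermediate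
12 | methyl (3S,4R)-3-[(1R)-1-(3,4-dimethoxyphenyl)prop-2-en-1-yl]-4-[3-methoxy-4-(methoxymethoxy)phenyl]-2-oxooxane-3-carboxylate (major C3 epimer) | O=C1OCC[C@H](c2ccc(OCOC)c(OC)c2)[C@@]1(C(=O)OC)[C@@H](c3ccc(OC)c(OC)c3)C=C | intermediate
13 | (4S)-3-[(1S)-1-(3,4-dimethoxyphenyl)prop-2-en-1-yl]-4-[3-methoxy-4-(methoxymethoxy)phenyl]oxan-2-one, mixture of C3 epimers | O=C1OCC[C@H](c2ccc(OCOC)c(OC)c2)C1[C@@H](c3ccc(OC)c(OC)c3)C=C | intermediate
14 | (3S,4S)-3-[(1S)-1-(3,4-dimethoxyphenyl)prop-2-en-1-yl]-4-[3-methoxy-4-(methoxymethoxy)phenyl]oxan-2-one (trans) | O=C1OCC[C@H](c2ccc(OCOC)c(OC)c2)[C@H]1[C@@H](c3ccc(OC)c(OC)c3)C=C | intermediate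
15 | (2S,3S)-2-[(1S)-1-(3,4-dimethoxyphenyl)prop-2-en-1-yl]-5-hydroxy-N-methoxy-3-[3-methoxy-4-(methoxymethoxy)phenyl]-N-methylpentanamide | CON(C)C(=O)[C@H]([C@@H](c1ccc(OC)c(OC)c1)C=C)[C@@H](c1ccc(OCOC)c(OC)c1)CCO | intermediate
16 | (2S,3S)-2-[(1S)-1-(3,4-dimethoxyphenyl)prop-2-en-1-yl]-N-methoxy-3-[3-methoxy-4-(methoxymethoxy)phenyl]-N-methyl-5-oxopentanamide | CON(C)C(=O)[C@H]([C@@H](c1ccc(OC)c(OC)c1)C=C)[C@@H](c1ccc(OCOC)c(OC)c1)CC=O | intermediate
17 | (2S,3S)-2-[(1S)-1-(3,4-dimethoxyphenyl)prop-2-en-1-yl]-N-methoxy-3-[3-methoxy-4-(methoxymethoxy)phenyl]-N-methylhex-5-enamide | CON(C)C(=O)[C@H]([C@@H](c1ccc(OC)c(OC)c1)C=C)[C@@H](c1ccc(OCOC)c(OC)c1)CC=C | intermediate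
18 | (1S,2S,6S)-2-(3,4-dimethoxyphenyl)-N-methoxy-6-[3-methoxy-4-(methoxymethoxy)phenyl]-N-methylcyclohex-3-ene-1-carboxamide | CON(C)C(=O)[C@@H]1[C@@H](c2ccc(OC)c(OC)c2)C=CC[C@@H]1c3ccc(OCOC)c(OC)c3 | intermediate
19 | 1-{(1S,2S,6S)-2-(3,4-dimethoxyphenyl)-6-[3-methoxy-4-(methoxymethoxy)phenyl]cyclohex-3-en-1-yl}ethan-1-one | CC(=O)[C@@H]1[C@@H](c2ccc(OC)c(OC)c2)C=CC[C@@H]1c3ccc(OCOC)c(OC)c3 | intermediate
20 | lithium enolate of 19 (lithium 1-{(1S,2S,6S)-2-(3,4-dimethoxyphenyl)-6-[3-methoxy-4-(methoxymethoxy)phenyl]cyclohex-3-en-1-yl}ethen-1-olate) | C=C(O[Li])[C@@H]1[C@@H](c2ccc(OC)c(OC)c2)C=CC[C@@H]1c3ccc(OCOC)c(OC)c3 | intermediate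
21 | (4E)-1-{(1S,2S,6S)-2-(3,4-dimethoxyphenyl)-6-[3-methoxy-4-(methoxymethoxy)phenyl]cyclohex-3-en-1-yl}-3-hydroxy-5-[3-methoxy-4-(methoxymethoxy)phenyl]pent-4-en-1-one, mixture at C3 of the chain | COCOc1ccc(/C=C/C(O)CC(=O)[C@@H]2[C@@H](c3ccc(OC)c(OC)c3)C=CC[C@@H]2c2ccc(OCOC)c(OC)c2)cc1OC | intermediate
22 | (2Z,4E)-1-{(1S,2S,6S)-2-(3,4-dimethoxyphenyl)-6-[3-methoxy-4-(methoxymethoxy)phenyl]cyclohex-3-en-1-yl}-3-hydroxy-5-[3-methoxy-4-(methoxymethoxy)phenyl]penta-2,4-dien-1-one | COCOc1ccc(/C=C/C(O)=C/C(=O)[C@@H]2[C@@H](c3ccc(OC)c(OC)c3)C=CC[C@@H]2c2ccc(OCOC)c(OC)c2)cc1OC | intermediate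
23 | (2Z,4E)-1-[(1S,2S,6S)-2-(3,4-dimethoxyphenyl)-6-(4-hydroxy-3-methoxyphenyl)cyclohex-3-en-1-yl]-3-hydroxy-5-(4-hydroxy-3-methoxyphenyl)penta-2,4-dien-1-one | COc1cc(/C=C/C(O)=C/C(=O)[C@@H]2[C@@H](c3ccc(OC)c(OC)c3)C=CC[C@@H]2c2ccc(O)c(OC)c2)ccc1O | target

**Totals**
Total steps: 17. Longest linear sequence: 14 steps (1 → 2 → 3 → 9 → 11 → 12 → 14 → 15 → 16 → 17 → 18 → 19 → 21 → 22 → 23); the carbonate branch 4 → 5 → 6 → 7 adds 3 steps.

**Three steps most likely to fail, with fallbacks**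

Step 8. The nucleophilic carbon of 11 is tertiary and sits next to an aryl-bearing carbon, so the Ir allylation may be slow or leak to the linear product. The fallback sets out from 11 and comes back at 14, replacing catalyst control at C2 by substrate-controlled conjugate addition. Krapcho removal of the ester from 11 (LiCl, H2O, DMSO, 140 °C) gives (4S)-4-[3-methoxy-4-(methoxymethoxy)phenyl]oxan-2-one F1. Its lithium enolate (LiN(SiMe3)2, THF, −78 °C) adds to veratraldehyde 4 to give the aldol adduct (4S)-3-[(3,4-dimethoxyphenyl)(hydroxy)methyl]-4-[3-methoxy-4-(methoxymethoxy)phenyl]oxan-2-one F2. MsCl/Et3N converts this into the mesylate (4S)-3-[(3,4-dimethoxyphenyl)(methanesulfonyloxy)methyl]-4-[3-methoxy-4-(methoxymethoxy)phenyl]oxan-2-one F3, and DBU eliminates it to the arylidene lactone (3E,4R)-3-[(3,4-dimethoxyphenyl)methylidene]-4-[3-methoxy-4-(methoxymethoxy)phenyl]oxan-2-one F4. CH2=CHMgBr with CuBr·SMe2 (THF, −40 °C) then adds vinyl to the exocyclic β-carbon; the ring aryl is held pseudoaxial by A(1,3) strain, so attack anti to it on the E-alkene should give the required (1S) side-chain centre. This yields the epimer mixture 13, which DBU equilibrates to 14.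

Step 10. The hindered δ-lactone may open incompletely, and the δ-hydroxy Weinreb amide can close back to 14. The fallback sets out from 14 and comes back at 15 by a stepwise opening with the alcohol protected. LiOH (THF/H2O) opens 14 to lithium (2S,3S)-2-[(1S)-1-(3,4-dimethoxyphenyl)prop-2-en-1-yl]-5-hydroxy-3-[3-methoxy-4-(methoxymethoxy)phenyl]pentanoate F5. TBSCl/imidazole (DMF) silylates both oxygens to give tert-butyldimethylsilyl (2S,3S)-5-[(tert-butyldimethylsilyl)oxy]-2-[(1S)-1-(3,4-dimethoxyphenyl)prop-2-en-1-yl]-3-[3-methoxy-4-(methoxymethoxy)phenyl]pentanoate F6. K2CO3 in aqueous MeOH cleaves only the silyl ester to give (2S,3S)-5-[(tert-butyldimethylsilyl)oxy]-2-[(1S)-1-(3,4-dimethoxyphenyl)prop-2-en-1-yl]-3-[3-methoxy-4-(methoxymethoxy)phenyl]pentanoic acid F7. Coupling with MeNHOMe·HCl (EDC·HCl, HOBt, i-Pr2NEt) gives (2S,3S)-5-[(tert-butyldimethylsilyl)oxy]-2-[(1S)-1-(3,4-dimethoxyphenyl)prop-2-en-1-yl]-N-methoxy-3-[3-methoxy-4-(methoxymethoxy)phenyl]-N-methylpentanamide F8. Bu4NF buffered with AcOH then frees 15, which is oxidised at once as in step 11.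

Step 14. The amide carbonyl lies between two branched carbons, so MeLi may add slowly or act as a base and epimerise C1. The fallback sets out from 18 and comes back at 19 through the aldehyde oxidation level, where the small hydride and the more electrophilic aldehyde overcome the hindrance. LiAlH4 (THF, −78 °C) reduces 18 to (1S,2S,6S)-2-(3,4-dimethoxyphenyl)-6-[3-methoxy-4-(methoxymethoxy)phenyl]cyclohex-3-ene-1-carbaldehyde F9. MeMgBr (THF, −78 °C) adds to give 1-{(1S,2S,6S)-2-(3,4-dimethoxyphenyl)-6-[3-methoxy-4-(methoxymethoxy)phenyl]cyclohex-3-en-1-yl}ethan-1-ol F10 as a carbinol mixture. Dess–Martin periodinane oxidises this to 19.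

**Further compounds**
F1 | step 8 | (4S)-4-[3-methoxy-4-(methoxymethoxy)phenyl]oxan-2-one | O=C1OCC[C@H](c2ccc(OCOC)c(OC)c2)C1
F2 | step 8 | (4S)-3-[(3,4-dimethoxyphenyl)(hydroxy)methyl]-4-[3-methoxy-4-(methoxymethoxy)phenyl]oxan-2-one (diastereomer mixture) | O=C1OCC[C@H](c2ccc(OCOC)c(OC)c2)C1C(O)c1ccc(OC)c(OC)c1
F3 | step 8 | (4S)-3-[(3,4-dimethoxyphenyl)(methanesulfonyloxy)methyl]-4-[3-methoxy-4-(methoxymethoxy)phenyl]oxan-2-one (diastereomer mixture) | O=C1OCC[C@H](c2ccc(OCOC)c(OC)c2)C1C(OS(C)(=O)=O)c1ccc(OC)c(OC)c1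
F4 | step 8 | (3E,4R)-3-[(3,4-dimethoxyphenyl)methylidene]-4-[3-methoxy-4-(methoxymethoxy)phenyl]oxan-2-one | O=C1OCC[C@H](c2ccc(OCOC)c(OC)c2)/C1=C\c1ccc(OC)c(OC)c1
F5 | step 10 | lithium (2S,3S)-2-[(1S)-1-(3,4-dimethoxyphenyl)prop-2-en-1-yl]-5-hydroxy-3-[3-methoxy-4-(methoxymethoxy)phenyl]pentanoate | [Li+].[O-]C(=O)[C@H]([C@@H](c1ccc(OC)c(OC)c1)C=C)[C@@H](c1ccc(OCOC)c(OC)c1)CCO
F6 | step 10 | tert-butyldimethylsilyl (2S,3S)-5-[(tert-butyldimethylsilyl)oxy]-2-[(1S)-1-(3,4-dimethoxyphenyl)prop-2-en-1-yl]-3-[3-methoxy-4-(methoxymethoxy)phenyl]pentanoate | CC(C)(C)[Si](C)(C)OC(=O)[C@H]([C@@H](c1ccc(OC)c(OC)c1)C=C)[C@@H](c1ccc(OCOC)c(OC)c1)CCO[Si](C)(C)C(C)(C)C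
F7 | step 10 | (2S,3S)-5-[(tert-butyldimethylsilyl)oxy]-2-[(1S)-1-(3,4-dimethoxyphenyl)prop-2-en-1-yl]-3-[3-methoxy-4-(methoxymethoxy)phenyl]pentanoic acid | OC(=O)[C@H]([C@@H](c1ccc(OC)c(OC)c1)C=C)[C@@H](c1ccc(OCOC)c(OC)c1)CCO[Si](C)(C)C(C)(C)C
F8 | step 10 | (2S,3S)-5-[(tert-butyldimethylsilyl)oxy]-2-[(1S)-1-(3,4-dimethoxyphenyl)prop-2-en-1-yl]-N-methoxy-3-[3-methoxy-4-(methoxymethoxy)phenyl]-N-methylpentanamide | CON(C)C(=O)[C@H]([C@@H](c1ccc(OC)c(OC)c1)C=C)[C@@H](c1ccc(OCOC)c(OC)c1)CCO[Si](C)(C)C(C)(C)C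
F9 | step 14 | (1S,2S,6S)-2-(3,4-dimethoxyphenyl)-6-[3-methoxy-4-(methoxymethoxy)phenyl]cyclohex-3-ene-1-carbaldehyde | O=C[C@@H]1[C@@H](c2ccc(OC)c(OC)c2)C=CC[C@@H]1c3ccc(OCOC)c(OC)c3
F10 | step 14 | 1-{(1S,2S,6S)-2-(3,4-dimethoxyphenyl)-6-[3-methoxy-4-(methoxymethoxy)phenyl]cyclohex-3-en-1-yl}ethan-1-ol (carbinol mixture) | CC(O)[C@@H]1[C@@H](c2ccc(OC)c(OC)c2)C=CC[C@@H]1c3ccc(OCOC)c(OC)c3
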